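**Retrosynthetic overview**
- Target ⇐ protected macrocycle by three late steps: primary silyl ether removal, C15 acetylation, unmasking of the side-chain diol.
- Ten-membered ring ⇐ C3–C4 bond by intramolecular B-alkyl Suzuki–Miyaura coupling (C3 alkylborane from a terminal diene, Z alkenyl iodide at C4).
- Key disconnection C6–C7: intermolecular zinc Barbier allylation of a Z 3-iodo-enal (C4–C6, C15) with a (5S)-3-(bromomethyl)butenolide (C7–C14, C1–C3). It creates the α-methylene lactone and sets C6 and C7 from C8; the O6 ester comes from an (R)-acetonide acid made from (S)-lactic acid.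
- Butenolide ⇐ ring-closing metathesis of an acrylate of a (3S)-dienol from (S)-epichlorohydrin (alkynylation, ylide homologation, carboalumination–iodination, then Stille vinylation); iodo-enal ⇐ but-2-yne-1,4-diol.
- Ring order: five-membered lactone first (as butenolide, step 8, transposed to the α-methylene lactone in step 20), ten-membered carbocycle last (step 22).

Assumption: germacrane numbering is used (ring C1–C10, lactone C11–C13 closed on O8, C14 methyl, C15 CH2OAc, ester on O6); the SMILES is read as 6R,7R,8S,2'R with an E 1(10) bond and a ring-cis 4,5 bond.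

**Route**

Step 1
Reactants: 1 (S)-epichlorohydrin; 2 ethynyltrimethylsilane
Product: 4 (2S)-1-chloro-5-(trimethylsilyl)pent-4-yn-2-ol, via lithium (trimethylsilyl)acetylide 3 (not isolated)
Conditions: n-BuLi, THF, −78 °C; BF3·OEt2; then 1, −78 °C
Reagents that add atoms: none
Why: BF3-promoted SN2 opening of the epoxide at its unsubstituted carbon by the lithium acetylide (Yamaguchi-type alkynylation) leaves the C–Cl bond and the carbinol centre (future C8) untouched.

Step 2
Reactants: 4 (2S)-1-chloro-5-(trimethylsilyl)pent-4-yn-2-ol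
Product: 6 (3S)-6-(trimethylsilyl)hex-1-en-5-yn-3-ol, via epoxide 5 (not isolated)
Conditions: trimethylsulfonium iodide (4 equiv), n-BuLi (3.9 equiv), THF, −20 °C → rt
Reagents that add atoms: trimethylsulfonium iodide, C[S+](C)C.[I-]
Why: excess dimethylsulfonium methylide closes the chlorohydrin to the terminal epoxide, then opens it and eliminates dimethyl sulfide (sulfonium-ylide one-carbon homologation of an epoxide to an allylic alcohol), so the carbinol centre is never a reaction site and stays S.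

Step 3
Reactants: 6 (3S)-6-(trimethylsilyl)hex-1-en-5-yn-3-ol
Product: 7 (3S)-hex-1-en-5-yn-3-ol
Conditions: K2CO3 (0.2 equiv), MeOH, rt
Reagents that add atoms: none
Why: base-catalysed methanolysis of the alkynyl C–Si bond (protodesilylation) is fast and touches nothing else.

Step 4
Reactants: 7 (3S)-hex-1-en-5-yn-3-ol
Product: 9 (3S,5E)-6-iodo-5-methylhexa-1,5-dien-3-ol, via alkenylalane 8 (not isolated)
Conditions: Me3Al (3 equiv), Cp2ZrCl2 (0.25 equiv), CH2Cl2, 0 °C → rt; then I2, THF, −30 → 0 °C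
Reagents that add atoms: trimethylaluminium, C[Al](C)C; iodine, II
Why: zirconium-catalysed Negishi carboalumination adds methyl and aluminium syn across the terminal alkyne with methyl on the internal carbon, and iodinolysis with retention gives the E alkenyl iodide (future C1=C10) while the much less reactive vinyl group is left alone.

Step 5
Reactants: 10 ethyl 2-(hydroxymethyl)prop-2-enoate
Product: 11 ethyl 2-({[tert-butyl(dimethyl)silyl]oxy}methyl)prop-2-enoate
Conditions: TBSCl, imidazole, CH2Cl2, 0 °C → rt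
Reagents that add atoms: tert-butyldimethylsilyl chloride, CC(C)(C)[Si](C)(C)Cl
Why: standard silyl ether formation on the primary allylic alcohol.

Step 6
Reactants: 11 ethyl 2-({[tert-butyl(dimethyl)silyl]oxy}methyl)prop-2-enoate
Product: 12 2-({[tert-butyl(dimethyl)silyl]oxy}methyl)prop-2-enoic acid
Conditions: LiOH·H2O, THF/H2O, 0 °C → rt; then cold 1 M HCl to pH 3–4
Reagents that add atoms: lithium hydroxide, [Li+].[OH-]
Why: saponification of the ethyl ester leaves the primary TBS ether intact.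

Step 7
Reactants: 9 (3S,5E)-6-iodo-5-methylhexa-1,5-dien-3-ol; 12 2-({[tert-butyl(dimethyl)silyl]oxy}methyl)prop-2-enoic acid
Product: 13 (3S,5E)-6-iodo-5-methylhexa-1,5-dien-3-yl 2-({[tert-butyl(dimethyl)silyl]oxy}methyl)prop-2-enoate
Conditions: DCC, DMAP (cat.), CH2Cl2, 0 °C → rt
Reagents that add atoms: none
Why: Steglich esterification acylates the secondary allylic alcohol at oxygen, so the carbinol centre is retained.

Step 8
Reactants: 13 (3S,5E)-6-iodo-5-methylhexa-1,5-dien-3-yl 2-({[tert-butyl(dimethyl)silyl]oxy}methyl)prop-2-enoate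
Product: 14 (5S)-3-({[tert-butyl(dimethyl)silyl]oxy}methyl)-5-[(2E)-3-iodo-2-methylprop-2-en-1-yl]furan-2(5H)-one
Conditions: second-generation Grubbs catalyst [RuCl2(H2IMes)(PCy3)(=CHPh)] (5 mol%), CH2Cl2 (5 mM), 40 °C
Reagents that add atoms: none
Why: ring-closing metathesis between the vinyl group and the 1,1-disubstituted acrylate closes the five-membered butenolide, the trisubstituted alkenyl iodide being inert to the ruthenium carbene.

Step 9
Reactants: 14 (5S)-3-({[tert-butyl(dimethyl)silyl]oxy}methyl)-5-[(2E)-3-iodo-2-methylprop-2-en-1-yl]furan-2(5H)-one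
Product: 15 (5S)-3-({[tert-butyl(dimethyl)silyl]oxy}methyl)-5-[(2E)-2-methylpenta-2,4-dien-1-yl]furan-2(5H)-one
Conditions: tributyl(vinyl)stannane, PdCl2(MeCN)2 (5 mol%), DMF, rt
Reagents that add atoms: tributyl(vinyl)stannane, C=C[Sn](CCCC)(CCCC)CCCC
Why: Stille cross-coupling of the alkenyl iodide proceeds with retention of the E geometry under neutral conditions that do not epimerise the base-sensitive butenolide γ-centre.

Step 10
Reactants: 15 (5S)-3-({[tert-butyl(dimethyl)silyl]oxy}methyl)-5-[(2E)-2-methylpenta-2,4-dien-1-yl]furan-2(5H)-one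
Product: 16 (5S)-3-(hydroxymethyl)-5-[(2E)-2-methylpenta-2,4-dien-1-yl]furan-2(5H)-one
Conditions: HF·pyridine, pyridine, THF, 0 °C → rt
Reagents that add atoms: none
Why: buffered fluoride desilylation frees the primary alcohol without base that could racemise the butenolide.

Step 11
Reactants: 16 (5S)-3-(hydroxymethyl)-5-[(2E)-2-methylpenta-2,4-dien-1-yl]furan-2(5H)-one
Product: 17 (5S)-3-(bromomethyl)-5-[(2E)-2-methylpenta-2,4-dien-1-yl]furan-2(5H)-one
Conditions: CBr4, PPh3, CH2Cl2, 0 °C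
Reagents that add atoms: carbon tetrabromide, BrC(Br)(Br)Br
Why: Appel bromination converts the primary allylic alcohol into the bromide under neutral conditions.

Step 12
Reactants: 18 but-2-yne-1,4-diol
Product: 19 4-{[tert-butyl(dimethyl)silyl]oxy}but-2-yn-1-ol
Conditions: TBSCl (1 equiv), imidazole, DMF, 0 °C → rt (diol 3 equiv)
Reagents that add atoms: tert-butyldimethylsilyl chloride, CC(C)(C)[Si](C)(C)Cl
Why: statistical monosilylation of the symmetric diol used in excess.

Step 13
Reactants: 19 4-{[tert-butyl(dimethyl)silyl]oxy}but-2-yn-1-ol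
Product: 21 (2Z)-4-{[tert-butyl(dimethyl)silyl]oxy}-3-iodobut-2-en-1-ol, via cyclic alkenylalanate 20 (not isolated)
Conditions: NaAlH2(OCH2CH2OMe)2 (Red-Al), THF, 0 °C; then I2, −78 → 0 °C
Reagents that add atoms: iodine, II
Why: alkoxide-directed trans-hydroalumination of the propargylic alcohol places aluminium on the distal alkyne carbon in a five-membered alanate, and iodinolysis with retention gives the Z iodide with iodine cis to CH2OH (the future ring-cis C4=C5 geometry).

Step 14
Reactants: 21 (2Z)-4-{[tert-butyl(dimethyl)silyl]oxy}-3-iodobut-2-en-1-ol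
Product: 22 (2Z)-4-{[tert-butyl(dimethyl)silyl]oxy}-3-iodobut-2-enal
Conditions: Dess–Martin periodinane, NaHCO3, CH2Cl2, 0 °C; use at once
Reagents that add atoms: none
Why: buffered Dess–Martin oxidation of the allylic alcohol gives the enal at 0 °C without Z-to-E isomerisation.

Step 15
Reactants: 23 (S)-lactic acid; 24 pivalaldehyde
Product: 25 (2S,5S)-2-tert-butyl-5-methyl-1,3-dioxolan-4-one
Conditions: TsOH·H2O (cat.), H2SO4 (cat.), pentane, reflux, Dean–Stark; crystallise at −78 °C
Reagents that add atoms: none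
Why: acid-catalysed acetalisation (Seebach self-regeneration of stereocentres) gives mainly the cis dioxolanone, purified by crystallisation, whose acetal centre stores the lactic acid chirality.

Step 16
Reactants: 25 (2S,5S)-2-tert-butyl-5-methyl-1,3-dioxolan-4-one
Product: 27 (2S,5R)-5-[(benzyloxy)methyl]-2-tert-butyl-5-methyl-1,3-dioxolan-4-one, via lithium enolate 26 (not isolated)
Conditions: LiN(i-Pr)2, THF, −78 °C; then benzyl chloromethyl ether, −78 → −30 °C
Reagents that add atoms: benzyl chloromethyl ether, ClCOCc1ccccc1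
Why: the planar lithium enolate is alkylated on the face opposite the tert-butyl group (Seebach alkylation), which fixes the quaternary centre as R.

Step 17
Reactants: 27 (2S,5R)-5-[(benzyloxy)methyl]-2-tert-butyl-5-methyl-1,3-dioxolan-4-one
Product: 29 methyl (2R)-2,3-dihydroxy-2-methylpropanoate, via hydroxymethyl dioxolanone 28 (not isolated)
Conditions: H2 (1 atm), 10% Pd/C, MeOH, rt; filter; then HCl (cat.), MeOH, reflux
Reagents that add atoms: methanol, CO
Why: hydrogenolysis removes the benzyl ether and acid-catalysed methanolysis (transesterification) opens the acylal to the methyl ester without touching the quaternary centre.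

Step 18
Reactants: 29 methyl (2R)-2,3-dihydroxy-2-methylpropanoate
Product: 30 methyl (4R)-2,2,4-trimethyl-1,3-dioxolane-4-carboxylate
Conditions: 2,2-dimethoxypropane, PPTS (cat.), acetone, rt
Reagents that add atoms: 2,2-dimethoxypropane, COC(C)(C)OC
Why: acid-catalysed transketalisation protects the 1,2-diol as its acetonide.

Step 19
Reactants: 30 methyl (4R)-2,2,4-trimethyl-1,3-dioxolane-4-carboxylate
Product: 31 (4R)-2,2,4-trimethyl-1,3-dioxolane-4-carboxylic acid
Conditions: LiOH·H2O, THF/MeOH/H2O, rt; then cold 1 M HCl to pH 4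
Reagents that add atoms: lithium hydroxide, [Li+].[OH-]
Why: saponification of the methyl ester, with the acetonide stable to base and the quaternary centre unable to epimerise.

Step 20 (key step)
Reactants: 17 (5S)-3-(bromomethyl)-5-[(2E)-2-methylpenta-2,4-dien-1-yl]furan-2(5H)-one; 22 (2Z)-4-{[tert-butyl(dimethyl)silyl]oxy}-3-iodobut-2-enal (1.5 equiv)
Product: 33 (4S,5S)-4-[(1S,2Z)-4-{[tert-butyl(dimethyl)silyl]oxy}-1-hydroxy-3-iodobut-2-en-1-yl]-3-methylidene-5-[(2E)-2-methylpenta-2,4-dien-1-yl]oxolan-2-one, via allylzinc bromide 32 (not isolated)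
Conditions: Zn dust, THF/sat. aq. NH4Cl (10:1), 0 °C → rt
Reagents that add atoms: none
Why: in this zinc Barbier carbonyl allylation the allylzinc adds through its γ-carbon (C7) to the aldehyde via a chair Zimmerman–Traxler transition state on the lactone face anti to the C8 side chain, which gives trans C7/C8 substituents and the anti C6 carbinol and unveils the α-methylene lactone.

Step 21
Reactants: 33 Barbier alcohol (as in step 20); 31 (4R)-2,2,4-trimethyl-1,3-dioxolane-4-carboxylic acid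
Product: 35 (1S,2Z)-4-{[tert-butyl(dimethyl)silyl]oxy}-3-iodo-1-{(2S,3R)-4-methylidene-2-[(2E)-2-methylpenta-2,4-dien-1-yl]-5-oxooxolan-3-yl}but-2-en-1-yl (4R)-2,2,4-trimethyl-1,3-dioxolane-4-carboxylate, via mixed anhydride 34 (not isolated)
Conditions: 31, 2,4,6-trichlorobenzoyl chloride, Et3N, THF, rt; then 33, DMAP, toluene, rt → 40 °C
Reagents that add atoms: none
Why: Yamaguchi esterification through the mixed anhydride and DMAP acylates the hindered secondary alcohol at oxygen, so C6 is retained.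

Step 22
Reactants: 35 seco ester (as in step 21)
Product: 37 (3aR,4R,5E,9E,11aS)-6-({[tert-butyl(dimethyl)silyl]oxy}methyl)-10-methyl-3-methylidene-2-oxo-2,3,3a,4,7,8,11,11a-octahydrocyclodeca[b]furan-4-yl (4R)-2,2,4-trimethyl-1,3-dioxolane-4-carboxylate, via alkylborane 36 (not isolated)
Conditions: 9-BBN (1.5 equiv), THF, 0 °C → rt; then syringe-pump addition to Pd(dppf)Cl2·CH2Cl2 (20 mol%), AsPh3 (40 mol%), aq. K3PO4, DMF/THF, 45 °C, 2 mM
Reagents that add atoms: none
Why: 9-BBN hydroborates the terminal carbon of the diene faster than the hindered or electron-poor alkenes, and intramolecular B-alkyl Suzuki–Miyaura coupling with the Z alkenyl iodide at high dilution closes the ten-membered ring with retention of both alkene geometries.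

Step 23
Reactants: 37 macrocyclic silyl ether (as in step 22)
Product: 38 (3aR,4R,5E,9E,11aS)-6-(hydroxymethyl)-10-methyl-3-methylidene-2-oxo-2,3,3a,4,7,8,11,11a-octahydrocyclodeca[b]furan-4-yl (4R)-2,2,4-trimethyl-1,3-dioxolane-4-carboxylate
Conditions: HF·pyridine, pyridine, THF, 0 °C → rt
Reagents that add atoms: none
Why: buffered fluoride desilylation removes the primary allylic TBS ether and leaves acetonide, esters and lactone intact.

Step 24
Reactants: 38 macrocyclic allylic alcohol (as in step 23)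
Product: 39 (3aR,4R,5E,9E,11aS)-6-[(acetyloxy)methyl]-10-methyl-3-methylidene-2-oxo-2,3,3a,4,7,8,11,11a-octahydrocyclodeca[b]furan-4-yl (4R)-2,2,4-trimethyl-1,3-dioxolane-4-carboxylate
Conditions: Ac2O, pyridine, DMAP (cat.), CH2Cl2, 0 °C
Reagents that add atoms: acetic anhydride, CC(=O)OC(C)=O
Why: DMAP-catalysed acetylation of the only free hydroxyl, the primary allylic one.

Step 25
Reactants: 39 macrocyclic acetate (as in step 24)
Product: 40 [(3aR,4R,5E,9E,11aS)-4-{[(2R)-2,3-dihydroxy-2-methylpropanoyl]oxy}-10-methyl-3-methylidene-2-oxo-2,3,3a,4,7,8,11,11a-octahydrocyclodeca[b]furan-6-yl]methyl acetate (target)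
Conditions: AcOH/H2O (4:1), 35 °C
Reagents that add atoms: none
Why: mild aqueous acetic acid effects acetal hydrolysis of the terminal acetonide while the esters, the lactone and the 1,5-diene tolerate the weakly acidic medium.

**Compound list**
1 | (S)-epichlorohydrin, (2S)-2-(chloromethyl)oxirane | ClC[C@@H]1CO1 | starting material
2 | ethynyltrimethylsilane | C#C[Si](C)(C)C | starting material
3 | lithium (trimethylsilyl)acetylide | [Li]C#C[Si](C)(C)C | intermediate
4 | (2S)-1-chloro-5-(trimethylsilyl)pent-4-yn-2-ol | ClC[C@@H](O)CC#C[Si](C)(C)C | intermediate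
5 | trimethyl{3-[(2S)-oxiran-2-yl]prop-1-yn-1-yl}silane | C1[C@@H](O1)CC#C[Si](C)(C)C | intermediate
6 | (3S)-6-(trimethylsilyl)hex-1-en-5-yn-3-ol | C=C[C@@H](O)CC#C[Si](C)(C)C | intermediate
7 | (3S)-hex-1-en-5-yn-3-ol | C=C[C@@H](O)CC#C | intermediate
8 | [(1E,4S)-4-(dimethylalumanyloxy)-2-methylhexa-1,5-dien-1-yl]dimethylalumane | C=C[C@@H](O[Al](C)C)C/C(C)=C/[Al](C)C | intermediate
9 | (3S,5E)-6-iodo-5-methylhexa-1,5-dien-3-ol | C=C[C@@H](O)C/C(C)=C/I | intermediate
10 | ethyl 2-(hydroxymethyl)prop-2-enoate | C=C(CO)C(=O)OCC | starting material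
11 | ethyl 2-({[tert-butyl(dimethyl)silyl]oxy}methyl)prop-2-enoate | C=C(CO[Si](C)(C)C(C)(C)C)C(=O)OCC | intermediate
12 | 2-({[tert-butyl(dimethyl)silyl]oxy}methyl)prop-2-enoic acid | C=C(CO[Si](C)(C)C(C)(C)C)C(=O)O | intermediate
13 | (3S,5E)-6-iodo-5-methylhexa-1,5-dien-3-yl 2-({[tert-butyl(dimethyl)silyl]oxy}methyl)prop-2-enoate | C=C(CO[Si](C)(C)C(C)(C)C)C(=O)O[C@H](C=C)C/C(C)=C/I | intermediate
14 | (5S)-3-({[tert-butyl(dimethyl)silyl]oxy}methyl)-5-[(2E)-3-iodo-2-methylprop-2-en-1-yl]furan-2(5H)-one | O=C1O[C@@H](C/C(C)=C/I)C=C1CO[Si](C)(C)C(C)(C)C | intermediate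
15 | (5S)-3-({[tert-butyl(dimethyl)silyl]oxy}methyl)-5-[(2E)-2-methylpenta-2,4-dien-1-yl]furan-2(5H)-one | O=C1O[C@@H](C/C(C)=C/C=C)C=C1CO[Si](C)(C)C(C)(C)C | intermediate
16 | (5S)-3-(hydroxymethyl)-5-[(2E)-2-methylpenta-2,4-dien-1-yl]furan-2(5H)-one | O=C1O[C@@H](C/C(C)=C/C=C)C=C1CO | intermediate
17 | (5S)-3-(bromomethyl)-5-[(2E)-2-methylpenta-2,4-dien-1-yl]furan-2(5H)-one | O=C1O[C@@H](C/C(C)=C/C=C)C=C1CBr | intermediate
18 | but-2-yne-1,4-diol | OCC#CCO | starting material
19 | 4-{[tert-butyl(dimethyl)silyl]oxy}but-2-yn-1-ol | OCC#CCO[Si](C)(C)C(C)(C)C | intermediate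
20 | sodium cyclic alkoxy(alkenyl)bis(2-methoxyethoxy)alanate from trans-hydroalumination of 19 | [Na+].COCCO[Al-]1(OCCOC)OCC=C1CO[Si](C)(C)C(C)(C)C | intermediate
21 | (2Z)-4-{[tert-butyl(dimethyl)silyl]oxy}-3-iodobut-2-en-1-ol | OC/C=C(\I)CO[Si](C)(C)C(C)(C)C | intermediate
22 | (2Z)-4-{[tert-butyl(dimethyl)silyl]oxy}-3-iodobut-2-enal | O=C/C=C(\I)CO[Si](C)(C)C(C)(C)C | intermediate
23 | (S)-lactic acid | C[C@H](O)C(=O)O | starting material
24 | pivalaldehyde | CC(C)(C)C=O | starting material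
25 | (2S,5S)-2-tert-butyl-5-methyl-1,3-dioxolan-4-one | C[C@@H]1O[C@H](C(C)(C)C)OC1=O | intermediate
26 | lithium (2S)-2-tert-butyl-5-methyl-1,3-dioxol-4-olate | CC1=C(O[Li])O[C@@H](C(C)(C)C)O1 | intermediate
27 | (2S,5R)-5-[(benzyloxy)methyl]-2-tert-butyl-5-methyl-1,3-dioxolan-4-one | C[C@]1(COCc2ccccc2)O[C@H](C(C)(C)C)OC1=O | intermediate
28 | (2S,5R)-2-tert-butyl-5-(hydroxymethyl)-5-methyl-1,3-dioxolan-4-one | C[C@]1(CO)O[C@H](C(C)(C)C)OC1=O | intermediate
29 | methyl (2R)-2,3-dihydroxy-2-methylpropanoate | COC(=O)[C@](C)(O)CO | intermediate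
30 | methyl (4R)-2,2,4-trimethyl-1,3-dioxolane-4-carboxylate | COC(=O)[C@]1(C)OC(C)(C)OC1 | intermediate
31 | (4R)-2,2,4-trimethyl-1,3-dioxolane-4-carboxylic acid | OC(=O)[C@]1(C)OC(C)(C)OC1 | intermediate
32 | bromo{[(5S)-5-[(2E)-2-methylpenta-2,4-dien-1-yl]-2-oxo-2,5-dihydrofuran-3-yl]methyl}zinc | O=C1O[C@@H](C/C(C)=C/C=C)C=C1C[Zn]Br | intermediate
33 | (4S,5S)-4-[(1S,2Z)-4-{[tert-butyl(dimethyl)silyl]oxy}-1-hydroxy-3-iodobut-2-en-1-yl]-3-methylidene-5-[(2E)-2-methylpenta-2,4-dien-1-yl]oxolan-2-one | C=C1C(=O)O[C@@H](C/C(C)=C/C=C)[C@@H]1[C@H](O)/C=C(\I)CO[Si](C)(C)C(C)(C)C | intermediate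
34 | (4R)-2,2,4-trimethyl-1,3-dioxolane-4-carboxylic 2,4,6-trichlorobenzoic anhydride | O=C(OC(=O)c1c(Cl)cc(Cl)cc1Cl)[C@]1(C)OC(C)(C)OC1 | intermediate
35 | (1S,2Z)-4-{[tert-butyl(dimethyl)silyl]oxy}-3-iodo-1-{(2S,3R)-4-methylidene-2-[(2E)-2-methylpenta-2,4-dien-1-yl]-5-oxooxolan-3-yl}but-2-en-1-yl (4R)-2,2,4-trimethyl-1,3-dioxolane-4-carboxylate | C=C1C(=O)O[C@@H](C/C(C)=C/C=C)[C@@H]1[C@H](OC(=O)[C@]2(C)OC(C)(C)OC2)/C=C(\I)CO[Si](C)(C)C(C)(C)C | intermediate
36 | B-alkyl-9-borabicyclo[3.3.1]nonane from 35 (boron on C3, the former terminal diene carbon) | C=C1C(=O)O[C@@H](C/C(C)=C/CCB2C3CCCC2CCC3)[C@@H]1[C@H](OC(=O)[C@]2(C)OC(C)(C)OC2)/C=C(\I)CO[Si](C)(C)C(C)(C)C | intermediate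
37 | (3aR,4R,5E,9E,11aS)-6-({[tert-butyl(dimethyl)silyl]oxy}methyl)-10-methyl-3-methylidene-2-oxo-2,3,3a,4,7,8,11,11a-octahydrocyclodeca[b]furan-4-yl (4R)-2,2,4-trimethyl-1,3-dioxolane-4-carboxylate | C=C1C(=O)O[C@H]2C/C(C)=C/CC/C(CO[Si](C)(C)C(C)(C)C)=C\[C@@H](OC(=O)[C@]3(C)OC(C)(C)OC3)[C@H]12 | intermediate
38 | (3aR,4R,5E,9E,11aS)-6-(hydroxymethyl)-10-methyl-3-methylidene-2-oxo-2,3,3a,4,7,8,11,11a-octahydrocyclodeca[b]furan-4-yl (4R)-2,2,4-trimethyl-1,3-dioxolane-4-carboxylate | C=C1C(=O)O[C@H]2C/C(C)=C/CC/C(CO)=C\[C@@H](OC(=O)[C@]3(C)OC(C)(C)OC3)[C@H]12 | intermediate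
39 | (3aR,4R,5E,9E,11aS)-6-[(acetyloxy)methyl]-10-methyl-3-methylidene-2-oxo-2,3,3a,4,7,8,11,11a-octahydrocyclodeca[b]furan-4-yl (4R)-2,2,4-trimethyl-1,3-dioxolane-4-carboxylate | C=C1C(=O)O[C@H]2C/C(C)=C/CC/C(COC(C)=O)=C\[C@@H](OC(=O)[C@]3(C)OC(C)(C)OC3)[C@H]12 | intermediate
40 | [(3aR,4R,5E,9E,11aS)-4-{[(2R)-2,3-dihydroxy-2-methylpropanoyl]oxy}-10-methyl-3-methylidene-2-oxo-2,3,3a,4,7,8,11,11a-octahydrocyclodeca[b]furan-6-yl]methyl acetate | C=C1C(=O)O[C@H]2C/C(C)=C/CC/C(COC(C)=O)=C\[C@@H](OC(=O)[C@](C)(O)CO)[C@H]12 | target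

**Totals and risks**

Total step count: 25. Longest linear sequence: 15 steps (1–4, 7–11, 20–25).

Most likely to fail, first: step 22. The 9-BBN must select the diene terminus over the α-methylene lactone, and the strained ten-membered ring must close faster than oligomerisation or β-hydride elimination. The fallback sets out from 35 and comes back at 37. Borane 36 is made as before but oxidised with NaBO3·4H2O (THF/H2O, rt) to the isolable primary alcohol F1, which is purified. I2, PPh3 and imidazole turn it into the primary alkyl iodide F2. Zinc dust with LiCl in THF at 30 °C inserts into the sp3 carbon–iodine bond only and gives the alkylzinc iodide F3. Slow addition of F3 to Pd2(dba)3 and SPhos in THF/NMP at 40 °C closes the ring by intramolecular Negishi coupling to 37.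

Second: step 20. The C6/C7 diastereoselectivity rests on the chair transition state, the Z iodo-enal 22 can isomerise or hydrolyse in the aqueous medium, and the allylzinc can be protonated. The fallback sets out from 17 and comes back at 33. Borylation of 17 with B2pin2 and catalytic Pd2(dba)3 (toluene, 50 °C) gives the isolable allylboronate F4. Its Sc(OTf)3-catalysed allylboration of 22 in dry toluene at 0 °C goes through a rigid closed chair to the boronic ester F5, which aqueous work-up hydrolyses to 33.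

Third: step 25. Acid may trigger transannular cyclisation of the 1,5-diene or ionise the allylic esters before the acetonide is gone. The fallback sets out from 35 and comes back at 40, moving the acid step in front of the ring closure. Aqueous trifluoroacetic acid in THF at 0 °C removes acetonide and TBS ether from the robust acyclic 35 to give the triol F6. TESOTf and 2,6-lutidine give the tris(triethylsilyl) ether F7. 9-BBN gives the alkylborane F8, which is cyclised exactly as in step 22 to the macrocycle F9. Buffered HF·pyridine frees the macrocyclic triol F10. Acetyl chloride (1.05 equiv) with 2,4,6-collidine in CH2Cl2 at −78 °C acetylates the unhindered primary allylic hydroxyl in preference to the neopentyl-type primary and the tertiary hydroxyl, giving 40.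

**Further compounds**
F1 | step 22 | primary alcohol from oxidation of 36 (C3–OH seco ester) | C=C1C(=O)O[C@@H](C/C(C)=C/CCO)[C@@H]1[C@H](OC(=O)[C@]2(C)OC(C)(C)OC2)/C=C(\I)CO[Si](C)(C)C(C)(C)C
F2 | step 22 | primary alkyl iodide (C3–iodo seco ester) | C=C1C(=O)O[C@@H](C/C(C)=C/CCI)[C@@H]1[C@H](OC(=O)[C@]2(C)OC(C)(C)OC2)/C=C(\I)CO[Si](C)(C)C(C)(C)C
F3 | step 22 | alkylzinc iodide from F2 | C=C1C(=O)O[C@@H](C/C(C)=C/CC[Zn]I)[C@@H]1[C@H](OC(=O)[C@]2(C)OC(C)(C)OC2)/C=C(\I)CO[Si](C)(C)C(C)(C)C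
F4 | step 20 | (5S)-5-[(2E)-2-methylpenta-2,4-dien-1-yl]-3-[(4,4,5,5-tetramethyl-1,3,2-dioxaborolan-2-yl)methyl]furan-2(5H)-one | O=C1O[C@@H](C/C(C)=C/C=C)C=C1CB2OC(C)(C)C(C)(C)O2
F5 | step 20 | pinacol boronic ester of alcohol 33 (O6–B) | C=C1C(=O)O[C@@H](C/C(C)=C/C=C)[C@@H]1[C@H](OB2OC(C)(C)C(C)(C)O2)/C=C(\I)CO
[Si](C)(C)C(C)(C)C
F6 | step 25 | acyclic triol from 35 (C15–OH and free side-chain diol) | C=C1C(=O)O[C@@H](C/C(C)=C/C=C)[C@@H]1[C@H](OC(=O)[C@](C)(O)CO)/C=C(\I)CO
F7 | step 25 | tris(triethylsilyl) ether of F6 | C=C1C(=O)O[C@@H](C/C(C)=C/C=C)[C@@H]1[C@H](OC(=O)[C@](C)(O[Si](CC)(CC)CC)CO[Si](CC)(CC)CC)/C=C(\I)CO[Si](CC)(CC)CC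
F8 | step 25 | B-alkyl-9-borabicyclo[3.3.1]nonane from F7 | C=C1C(=O)O[C@@H](C/C(C)=C/CCB2C3CCCC2CCC3)[C@@H]1[C@H](OC(=O)[C@](C)(O[Si](CC)(CC)CC)CO[Si](CC)(CC)CC)/C=C(\I)CO[Si](CC)(CC)CC
F9 | step 25 | macrocyclic tris(triethylsilyl) ether | C=C1C(=O)O[C@H]2C/C(C)=C/CC/C(CO[Si](CC)(CC)CC)=C\[C@@H](OC(=O)[C@](C)(O[Si](CC)(CC)CC)CO[Si](CC)(CC)CC)[C@H]12
F10 | step 25 | macrocyclic triol (15-deacetyl target) | C=C1C(=O)O[C@H]2C/C(C)=C/CC/C(CO)=C\[C@@H](OC(=O)[C@](C)(O)CO)[C@H]12
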